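All runs come from a simulation with made-up constants, and the scatter is random.

The chair opened with an impossibility: on the proposed steps, a molecule cannot be isomer of the product before it has been target. So the isomer in a flask depends on how long each molecule has been target, and the meeting agreed to follow one molecule.

| flask | substrate | partner | temperature | remark | time |
|---|---|---|---|---|---|
| oak | 10 mM | 25 mM | 20 °C | run made earlier |  |
| birch | 10 mM | 12 mM | 31 °C | run made earlier |  |
| maple | 10 mM | 50 mM | 20 °C | run made earlier |  |
| Sunday's | 10 mM | 25.0 mM (fed, over 30 min) |  | the addition at −15 °C, then warmed to 25 °C; the feed brings no volume worth counting | 80 min |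
| Saturday's | 10 mM (fed, over 30 min) | 25.0 mM | 25 °C | all else is in the flask from the start; the feed brings no volume worth counting | 80 min |
| Friday's | 10 mM | 25.0 mM | 25 °C | everything together at the start | 80 min |
| Thursday's | 10 mM | 25.0 mM (fed, over 30 min) | 25 °C | all else is in the flask from the start; the feed brings no volume worth counting | 80 min |

| run | time / min | isomer of the product / % | target / % |
|---|---|---|---|
| oak | 5.00 | 0 | 1.1 |
| oak | 15.0 | 0.6 | 12.4 |
| oak | 30.0 | 3.8 | 32.9 |
| oak | 40.0 | 7.9 | 43.9 |
| oak | 60.0 | 17.8 | 56.9 |
| oak | 80.0 | 27.7 | 59.3 |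
| birch | 12.0 | 4.9 | 21.0 |
| birch | 25.0 | 18.6 | 36.0 |
| birch | 40.0 | 33.3 | 40.2 |
| birch | 50.0 | 40.4 | 40.3 |
| birch | 60.0 | 45.4 | 39.6 |
| birch | 80.0 | 51.4 | 39.4 |
| maple | 5.00 | 0.3 | 2.9 |
| maple | 15.0 | 1.0 | 22.4 |
| maple | 30.0 | 7.0 | 53.6 |
| maple | 40.0 | 13.0 | 65.3 |
| maple | 60.0 | 25.4 | 68.8 |
| maple | 80.0 | 35.7 | 63.0 |

(scatter of a reading: 0.3 percentage points)

- the flask that comes out highest in amount of isomer of the product, in percent of the substrate charged, or "all alike" when all lie within 1.5 percentage points (Sunday's / Saturday's / Friday's / Thursday's / all alike)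
- isomer of the product at the end, in percent of the substrate charged, Sunday's
- isomer of the product at the end, in percent of the substrate charged, Saturday's
- isomer of the product at the end, in percent of the substrate charged, Friday's
- isomer of the product at the end, in percent of the substrate charged, Thursday's

The first speaker took the fork between target and isomer. She wrote the balance as the climb of c(isomer) = forward constant × c(target) − back constant × c(isomer), and said two stretches of one run give both constants. In birch the isomer climbs by 0.00980 min⁻¹ of the charge, later by 0.00300 min⁻¹. That gives a sum of constants, the relaxation rate, of 0.0817 min⁻¹ at 31 °C, and an isomer share at balance of 59.2 %. Oak, treated alike, gives 0.0218 min⁻¹ at 20 °C. Interpolating the logarithm to 25 °C gives 0.0397 min⁻¹, hence the flip half-life, the time in which a molecule's distance from the balance share halves: 17.4 min.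

The second speaker dated the births. Oak holds half of its charge as target and isomer at 40.0 min. Assuming supply speeds up as the flip does, the mean birth at 25 °C falls near 21.9 min. My reckoning keeps the share and gives:

- Friday's: 53.3 %.
- Thursday's and Saturday's, with birth delayed by half the feed: 48.5 %.
- Sunday's, its cold 30 min counted as lost and its sum taken as oak's last: 34.6 %.

Friday's therefore comes out highest.

The forecast names Friday's, with 50 % there, 46 % for Saturday's, 43 % for Thursday's and 34 % for Sunday's, on the ground that “Feeding delays target, so the isomer has less time”.

The flasks give Friday's highest: 49.0 %, then Saturday's 44.4 %, Thursday's 42.4 % and Sunday's 32.0 %.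

    target ⇌ isomer of the product (K = 1.50, k = 3.70 × 10⁻⁴ s⁻¹, Ea = 97.0 kJ mol⁻¹, ΔH = −5.00 kJ mol⁻¹)
    substrate + target ⇌ idle adduct, settled at all times (K = 900 M⁻¹, ΔH = −61.0 kJ mol⁻¹)
    open intermediate + second intermediate → target (k = 0.0770 M⁻¹ s⁻¹, Ea = 63.0 kJ mol⁻¹)
    substrate → open intermediate (k = 0.0100 s⁻¹, Ea = 85.0 kJ mol⁻¹)
    partner → second intermediate (k = 6.80 × 10⁻⁴ s⁻¹, Ea = 86.0 kJ mol⁻¹)
    (constants at 25 °C)

Friday's relaxes with a half-life of 18.7 min for target and isomer, shorter than its 80 min, yet its isomer stands at 49.0 % against 60.0 % at 800 min, so at the asked time the flask is under kinetic rather than thermodynamic control. Put back through my own flip half-life 17.4 min and share 59.2 %, not through the constants above, the isomer's part of target plus isomer gives an estimated mean age of 46.3 min for Friday's, and for Sunday's, with 32.0 % of isomer beside 56.5 % of target, an estimated 23.7 min.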